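**Retrosynthetic overview**

1. Late stage: the tiglate on O3 and the umbelliferone ether on C11 come from triol 18; the C8 carbinol comes from methyl addition to a C8 ketone, C11 from a formaldehyde aldol at C9, and the C8 oxygen from allylic oxidation.
2. Ring A is opened at C2–C3 and C4–C5: C3 and C4 with its two methyl groups are an isobutyric acid unit, carried as the ester of a C7 allylic alcohol on a cyclohexene ring B.
3. Key step: Ireland–Claisen rearrangement forms C4–C5, relays the C7 oxygen to C3 and sets C5; lithium–iodine exchange and acyl substitution in the same flask form C2–C3.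
4. Enabling feature: in ring A the oxygen-bearing C3 lies next to the quaternary gem-dimethyl C4, and C4 is bonded to C5, which is an allylic terminus (C5=C6–C7–O) in the ring B precursor; C10 is preset by a Johnson–Claisen rearrangement.
5. Ring order: ring B is present from the start (3-methylcyclohex-2-en-1-one), ring A is closed in the key step, and the coumarin is attached last.

Key step: step 8

Remark: the decalin carbons carry drimane numbers (C1–C10; C11 is the CH2O carbon on C9); the target is read as the 3R,5S,8R,9S,10R isomer (trans ring fusion, axial CH2OAr on C9 trans to the C10 methyl group, axial C8 hydroxyl cis to it) with an (E)-2-methylbut-2-enoate (tiglate) on O3.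

**Route**

Step 1
Reactants: 1 3-methylcyclohex-2-en-1-one
Product: 2 (1R)-3-methylcyclohex-2-en-1-ol
Conditions: (S)-2-methyl-CBS-oxazaborolidine (10 mol %), catecholborane, toluene, −78 °C
Reagents that add atoms: none
Why: Corey–Bakshi–Shibata reduction, in which the oxazaborolidine–borane complex should deliver hydride to one face of the enone carbonyl (alkenyl arm as the large group), so the catalyst sets the carbinol centre as R.

Step 2
Reactants: 2 (1R)-3-methylcyclohex-2-en-1-ol; 3 triethyl orthoacetate
Product: 4 ethyl 2-[(1R)-1-methylcyclohex-2-en-1-yl]acetate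
Conditions: EtCO2H (cat.), 140 °C, EtOH distilled off
Reagents that add atoms: none
Why: Johnson–Claisen rearrangement, in which the ketene acetal on the allylic oxygen shifts suprafacially onto the methyl-bearing alkene carbon, so the carbinol configuration is relayed to the new quaternary centre (future C10) and the double bond moves next to it.

Step 3
Reactants: 4 ethyl 2-[(1R)-1-methylcyclohex-2-en-1-yl]acetate
Product: 5 2-[(1R)-1-methylcyclohex-2-en-1-yl]ethan-1-ol
Conditions: LiAlH4, Et2O, 0 °C
Reagents that add atoms: none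
Why: LiAlH4 reduction of an ester to the primary alcohol, which leaves the isolated alkene and the quaternary centre untouched.

Step 4
Reactants: 5 2-[(1R)-1-methylcyclohex-2-en-1-yl]ethan-1-ol
Product: 6 (3R)-3-(2-iodoethyl)-3-methylcyclohex-1-ene
Conditions: I2, PPh3, imidazole, CH2Cl2, 0 °C to rt
Reagents that add atoms: iodine, II
Why: Appel-type iodination of an unhindered primary alcohol by SN2 displacement of the alkoxyphosphonium ion, with no stereocentre involved.

Step 5
Reactants: 6 (3R)-3-(2-iodoethyl)-3-methylcyclohex-1-ene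
Product: 7 (4R)-4-(2-iodoethyl)-4-methylcyclohex-2-en-1-one
Conditions: Rh2(C6H10NO)4 (dirhodium tetrakis(caprolactamate), 1 mol %), t-BuOOH, K2CO3, CH2Cl2, rt
Reagents that add atoms: tert-butyl hydroperoxide, CC(C)(C)OO
Why: radical allylic C–H oxidation, in which the only allylic hydrogens sit on the ring CH2 remote from the quaternary carbon and oxygen should enter at that unhindered end of the allyl radical to give the 4,4-disubstituted enone (future C7 carbonyl).

Step 6
Reactants: 7 (4R)-4-(2-iodoethyl)-4-methylcyclohex-2-en-1-one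
Product: 8 (1S,4R)-4-(2-iodoethyl)-4-methylcyclohex-2-en-1-ol
Conditions: (R)-2-methyl-CBS-oxazaborolidine (10 mol %), catecholborane, toluene, −78 °C
Reagents that add atoms: none
Why: Corey–Bakshi–Shibata reduction under reagent control (the remote quaternary centre gives no bias), in which the R catalyst should give the 1S carbinol with the oxygen cis to the methyl group, as step 8 requires.

Step 7
Reactants: 8 (1S,4R)-4-(2-iodoethyl)-4-methylcyclohex-2-en-1-ol; 9 2-methylpropanoyl chloride
Product: 10 (1S,4R)-4-(2-iodoethyl)-4-methylcyclohex-2-en-1-yl 2-methylpropanoate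
Conditions: pyridine, DMAP (cat.), CH2Cl2, 0 °C
Reagents that add atoms: none
Why: DMAP-catalysed acylation of a secondary allylic alcohol, which installs the isobutyrate that becomes C3, C4 and the two C4 methyl groups.

Step 8
Reactants: 10 (1S,4R)-4-(2-iodoethyl)-4-methylcyclohex-2-en-1-yl 2-methylpropanoate
Product: 13 (4aR,8aS)-1,1,4a-trimethyl-3,4,4a,5,6,8a-hexahydronaphthalen-2(1H)-one, via silyl ketene acetal 11 (not isolated), via trimethylsilyl ester 12 (not isolated)
Conditions: TMSCl, then LDA, THF, −78 °C, then 65 °C; volatiles removed; Et2O, t-BuLi (2.2 equiv), −78 to 0 °C; aq NH4Cl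
Reagents that add atoms: none
Why: In situ silylation of the ester enolate gives silyl ketene acetal 11, whose [3,3] sigmatropic shift (Ireland–Claisen rearrangement) forms the C4–C5 bond and moves the C7 oxygen into the carboxyl group that becomes the C3 carbonyl; because C4 carries two methyl groups there is no enolate-geometry or chair/boat issue. The shift is suprafacial, so the new bond at C5 forms on the face that carried the C7 oxygen, cis to the C10 methyl group and trans to the iodoethyl chain, which fixes C5 (S) and with it the trans ring fusion. After removal of the amine and excess silyl chloride, lithium–iodine exchange should be faster than attack of tert-butyllithium on the hindered silyl ester 12, and the primary alkyllithium closes ring A by a 6-exo-trig nucleophilic acyl substitution (Parham-type cycloacylation) that forms the C2–C3 bond and expels trimethylsilanolate to give ketone 13. The closest known reaction types are the Ireland–Claisen rearrangement of cyclohex-2-enyl esters to build a quaternary carbon and the exchange-initiated cyclisation of iodo esters to cycloalkanones. The selectivity needed is chemoselectivity at the iodide, secured by the internal silyl chloride quench (no free enolate to alkylate it) and by the trans, diequatorial placement of the two side chains on ring B, which holds the carbanion next to the acyl group.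

Step 9
Reactants: 13 (4aR,8aS)-1,1,4a-trimethyl-3,4,4a,5,6,8a-hexahydronaphthalen-2(1H)-one
Product: 14 (2R,4aR,8aS)-1,1,4a-trimethyl-1,2,3,4,4a,5,6,8a-octahydronaphthalen-2-ol
Conditions: NaBH4, MeOH, 0 °C
Reagents that add atoms: none
Why: NaBH4 reduction of a 4,4-dimethyl-3-oxo trans-decalin, in which hydride attacks axially, away from the axial C4 methyl group, so the C3 hydroxyl is set equatorial (R), cis to the C10 methyl group.

Step 10
Reactants: 14 (2R,4aR,8aS)-1,1,4a-trimethyl-1,2,3,4,4a,5,6,8a-octahydronaphthalen-2-ol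
Product: 15 (4aS,6R,8aS)-6-hydroxy-5,5,8a-trimethyl-4a,5,6,7,8,8a-hexahydronaphthalen-2(1H)-one
Conditions: Rh2(C6H10NO)4 (1 mol %), t-BuOOH, K2CO3, CH2Cl2, rt
Reagents that add atoms: tert-butyl hydroperoxide, CC(C)(C)OO
Why: the same radical allylic oxidation as in step 5, in which hydrogen abstraction should occur at the C8 methylene (the other allylic C–H, on C5, is tertiary and buried between two quaternary carbons) and give the C8 enone while the hindered C3 carbinol survives.

Step 11
Reactants: 15 (4aS,6R,8aS)-6-hydroxy-5,5,8a-trimethyl-4a,5,6,7,8,8a-hexahydronaphthalen-2(1H)-one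
Product: 16 (1S,4aS,6R,8aR)-6-hydroxy-1-(hydroxymethyl)-5,5,8a-trimethyl-4a,5,6,7,8,8a-hexahydronaphthalen-2(1H)-one
Conditions: LDA (2.2 equiv), THF, −78 °C; CH2O (gas, from cracked paraformaldehyde), −78 °C; aq NH4Cl
Reagents that add atoms: formaldehyde, C=O
Why: kinetic α′-deprotonation of the enone (after the alkoxide has formed) gives the cross-conjugated C8–C9 enolate, whose aldol addition to formaldehyde should occur on the face opposite the axial C10 methyl group and set C9 (S) with the CH2OH group axial, while the hemiformal on O3 reverts on work-up.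

Step 12
Reactants: 16 (1S,4aS,6R,8aR)-6-hydroxy-1-(hydroxymethyl)-5,5,8a-trimethyl-4a,5,6,7,8,8a-hexahydronaphthalen-2(1H)-one
Product: 17 (1S,2R,4aS,6R,8aR)-1-(hydroxymethyl)-2,5,5,8a-tetramethyl-1,2,4a,5,6,7,8,8a-octahydronaphthalene-2,6-diol
Conditions: MeLi, CeCl3 (5 equiv each), THF, −78 °C
Reagents that add atoms: methyllithium, [Li]C
Why: 1,2-addition of the weakly basic organocerium reagent, in which attack syn to the axial C10 methyl group is blocked, so methyl should enter from the face of the C9 substituent and give the C8 hydroxyl (R) cis to the C10 methyl group without enolisation or retro-aldol cleavage.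

Step 13
Reactants: 17 (1S,2R,4aS,6R,8aR)-1-(hydroxymethyl)-2,5,5,8a-tetramethyl-1,2,4a,5,6,7,8,8a-octahydronaphthalene-2,6-diol
Product: 18 (1S,2R,4aS,6R,8aR)-1-(hydroxymethyl)-2,5,5,8a-tetramethyldecahydronaphthalene-2,6-diol
Conditions: H2 (1 atm), PtO2, EtOAc, rt
Reagents that add atoms: none
Why: heterogeneous hydrogenation of the disubstituted C6–C7 alkene, which forms no stereocentre and in a neutral solvent should spare the allylic tertiary alcohol.

Step 14
Reactants: 18 (1S,2R,4aS,6R,8aR)-1-(hydroxymethyl)-2,5,5,8a-tetramethyldecahydronaphthalene-2,6-diol; 19 7-hydroxy-2H-chromen-2-one (umbelliferone)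
Product: 20 7-{[(1S,2R,4aS,6R,8aR)-2,6-dihydroxy-2,5,5,8a-tetramethyldecahydronaphthalen-1-yl]methoxy}-2H-chromen-2-one
Conditions: PPh3, DIAD, THF, 0 °C to rt
Reagents that add atoms: none
Why: Mitsunobu etherification, in which only the primary C11 hydroxyl is activated (the C3 carbinol is neopentylic, the C8 carbinol tertiary) and the acidic 7-hydroxycoumarin displaces the oxyphosphonium group without touching a stereocentre.

Step 15
Reactants: 20 7-{[(1S,2R,4aS,6R,8aR)-2,6-dihydroxy-2,5,5,8a-tetramethyldecahydronaphthalen-1-yl]methoxy}-2H-chromen-2-one; 21 (2E)-2-methylbut-2-enoyl chloride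
Product: 22 (2R,4aR,5S,6R,8aS)-6-hydroxy-1,1,4a,6-tetramethyl-5-{[(2-oxo-2H-chromen-7-yl)oxy]methyl}decahydronaphthalen-2-yl (2E)-2-methylbut-2-enoate (CNP0189964.3)
Conditions: pyridine, DMAP (cat.), CH2Cl2, 40 °C
Reagents that add atoms: none
Why: DMAP-catalysed acylation of the equatorial C3 hydroxyl (the tertiary C8 hydroxyl does not react) with the E-configured acid chloride, whose geometry is carried into the tiglate.

**Compound list**

1 | 3-methylcyclohex-2-en-1-one | CC1=CC(=O)CCC1 | starting material
2 | (1R)-3-methylcyclohex-2-en-1-ol | CC1=C[C@H](O)CCC1 | intermediate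
3 | triethyl orthoacetate (1,1,1-triethoxyethane) | CC(OCC)(OCC)OCC | starting material
4 | ethyl 2-[(1R)-1-methylcyclohex-2-en-1-yl]acetate | CCOC(=O)C[C@]1(C)C=CCCC1 | intermediate
5 | 2-[(1R)-1-methylcyclohex-2-en-1-yl]ethan-1-ol | OCC[C@]1(C)C=CCCC1 | intermediate
6 | (3R)-3-(2-iodoethyl)-3-methylcyclohex-1-ene | ICC[C@]1(C)C=CCCC1 | intermediate
7 | (4R)-4-(2-iodoethyl)-4-methylcyclohex-2-en-1-one | ICC[C@]1(C)C=CC(=O)CC1 | intermediate
8 | (1S,4R)-4-(2-iodoethyl)-4-methylcyclohex-2-en-1-ol | ICC[C@]1(C)C=C[C@@H](O)CC1 | intermediate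
9 | 2-methylpropanoyl chloride | CC(C)C(Cl)=O | starting material
10 | (1S,4R)-4-(2-iodoethyl)-4-methylcyclohex-2-en-1-yl 2-methylpropanoate | ICC[C@]1(C)C=C[C@@H](OC(=O)C(C)C)CC1 | intermediate
11 | 1-{[(1S,4R)-4-(2-iodoethyl)-4-methylcyclohex-2-en-1-yl]oxy}-2-methyl-1-[(trimethylsilyl)oxy]prop-1-ene (silyl ketene acetal) | ICC[C@]1(C)C=C[C@@H](OC(O[Si](C)(C)C)=C(C)C)CC1 | intermediate
12 | trimethylsilyl 2-[(1S,6R)-6-(2-iodoethyl)-6-methylcyclohex-2-en-1-yl]-2-methylpropanoate | ICC[C@]1(C)[C@H](C=CCC1)C(C)(C)C(=O)O[Si](C)(C)C | intermediate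
13 | (4aR,8aS)-1,1,4a-trimethyl-3,4,4a,5,6,8a-hexahydronaphthalen-2(1H)-one | O=C1CC[C@]2(C)[C@H](C=CCC2)C1(C)C | intermediate
14 | (2R,4aR,8aS)-1,1,4a-trimethyl-1,2,3,4,4a,5,6,8a-octahydronaphthalen-2-ol | O[C@@H]1CC[C@]2(C)[C@H](C=CCC2)C1(C)C | intermediate
15 | (4aS,6R,8aS)-6-hydroxy-5,5,8a-trimethyl-4a,5,6,7,8,8a-hexahydronaphthalen-2(1H)-one | O[C@@H]1CC[C@]2(C)[C@H](C=CC(=O)C2)C1(C)C | intermediate
16 | (1S,4aS,6R,8aR)-6-hydroxy-1-(hydroxymethyl)-5,5,8a-trimethyl-4a,5,6,7,8,8a-hexahydronaphthalen-2(1H)-one | O[C@@H]1CC[C@]2(C)[C@H](C=CC(=O)[C@@H]2CO)C1(C)C | intermediate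
17 | (1S,2R,4aS,6R,8aR)-1-(hydroxymethyl)-2,5,5,8a-tetramethyl-1,2,4a,5,6,7,8,8a-octahydronaphthalene-2,6-diol | O[C@@H]1CC[C@]2(C)[C@H](C=C[C@@](C)(O)[C@@H]2CO)C1(C)C | intermediate
18 | (1S,2R,4aS,6R,8aR)-1-(hydroxymethyl)-2,5,5,8a-tetramethyldecahydronaphthalene-2,6-diol | O[C@@H]1CC[C@]2(C)[C@H](CC[C@@](C)(O)[C@@H]2CO)C1(C)C | intermediate
19 | 7-hydroxy-2H-chromen-2-one (umbelliferone) | Oc1ccc2ccc(=O)oc2c1 | starting material
20 | 7-{[(1S,2R,4aS,6R,8aR)-2,6-dihydroxy-2,5,5,8a-tetramethyldecahydronaphthalen-1-yl]methoxy}-2H-chromen-2-one | O[C@@H]1CC[C@]2(C)[C@H](CC[C@@](C)(O)[C@@H]2COc2ccc3ccc(=O)oc3c2)C1(C)C | intermediate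
21 | (2E)-2-methylbut-2-enoyl chloride (tigloyl chloride) | C/C=C(\C)C(Cl)=O | starting material
22 | (2R,4aR,5S,6R,8aS)-6-hydroxy-1,1,4a,6-tetramethyl-5-{[(2-oxo-2H-chromen-7-yl)oxy]methyl}decahydronaphthalen-2-yl (2E)-2-methylbut-2-enoate | C/C=C(\C)C(=O)O[C@@H]1CC[C@]2(C)[C@H](CC[C@@](C)(O)[C@@H]2COc2ccc3ccc(=O)oc3c2)C1(C)C | target

**Step count and risks**

Total step count: 15. Longest linear sequence: 15 steps (1 to 22); compounds 3, 9, 19 and 21 are commercial inputs.

Steps most likely to fail:

1. Step 8. The sigmatropic shift has to form a bond between a quaternary carbon and a ring carbon flanked by another quaternary centre and may be slow. The iodide may be lost by elimination or alkylation during enolisation. In the second stage, protonation of the alkyllithium or direct attack of tert-butyllithium on the silyl ester may compete with ring closure. Fallback, setting out from alcohol 8: heating with 1,1-dimethoxy-2-methylpropane and a trace of 2,4-dinitrophenol in xylene at 150 °C should give, by acetal exchange and loss of methanol, (3R,6S)-3-(2-iodoethyl)-3-methyl-6-[(2-methylprop-1-en-1-yl)oxy]cyclohex-1-ene F1. This undergoes Claisen rearrangement in the same pot, with the same suprafacial transfer, to 2-[(1S,6R)-6-(2-iodoethyl)-6-methylcyclohex-2-en-1-yl]-2-methylpropanal F2. Barbier ring closure with SmI2 and HMPA in THF should then give alcohol 14 together with its C3 epimer (2S,4aR,8aS)-1,1,4a-trimethyl-1,2,3,4,4a,5,6,8a-octahydronaphthalen-2-ol F3. Oxidation of the mixture with Dess–Martin periodinane returns to the route at ketone 13.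

2. Step 10. The oxidant may also attack the secondary carbinol, abstract the tertiary allylic hydrogen on C5, or deliver oxygen to the other end of the allyl radical (enone transposition). Fallback, setting out from alcohol 14: SeO2 (cat.) with t-BuOOH in CH2Cl2 should hydroxylate the C8 methylene by an ene reaction and 2,3-shift to give (2R,4aS,8aS)-1,1,4a-trimethyl-1,2,3,4,4a,5,6,8a-octahydronaphthalene-2,6-diol F4 (C6 epimers). MnO2 oxidises only the allylic carbinol, which returns to the route at enone 15.

3. Step 12. Facial selectivity at C8 may be poor because the axial CH2OH group on C9 shields the face the reagent has to use, and the β-hydroxy ketone may undergo retro-aldol cleavage or C9 epimerisation. Fallback, setting out from enone 15 and replacing steps 11 to 13, so that C8 is set while C9 is trigonal: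
   - α′-Formylation (LDA, then 2,2,2-trifluoroethyl formate) should give (4aS,6R,8aR)-6-hydroxy-1-[(Z)-hydroxymethylidene]-5,5,8a-trimethyl-4a,5,6,7,8,8a-hexahydronaphthalen-2(1H)-one F5.
   - Silylation of the enol oxygen (TBSCl, imidazole) gives (4aS,6R,8aR)-1-[(E)-{[tert-butyl(dimethyl)silyl]oxy}methylidene]-6-hydroxy-5,5,8a-trimethyl-4a,5,6,7,8,8a-hexahydronaphthalen-2(1H)-one F6.
   - MeLi/CeCl3 adds to C8 anti to the C10 methyl group, with no axial neighbour in the way, giving (2R,4aS,6R,8aR)-1-[(E)-{[tert-butyl(dimethyl)silyl]oxy}methylidene]-2,5,5,8a-tetramethyl-1,2,4a,5,6,7,8,8a-octahydronaphthalene-2,6-diol F7.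
   - Hydroxyl-directed hydrogenation with [Ir(cod)(PCy3)(py)]PF6 and H2 in CH2Cl2 saturates both alkenes and delivers hydrogen to C9 from the face of the C8 hydroxyl, giving (1S,2R,4aS,6R,8aR)-1-({[tert-butyl(dimethyl)silyl]oxy}methyl)-2,5,5,8a-tetramethyldecahydronaphthalene-2,6-diol F8.
   - Bu4NF in THF returns to the route at triol 18.

Further compounds
F1 | step 8 | (3R,6S)-3-(2-iodoethyl)-3-methyl-6-[(2-methylprop-1-en-1-yl)oxy]cyclohex-1-ene | ICC[C@]1(C)C=C[C@@H](OC=C(C)C)CC1
F2 | step 8 | 2-[(1S,6R)-6-(2-iodoethyl)-6-methylcyclohex-2-en-1-yl]-2-methylpropanal | ICC[C@]1(C)[C@H](C=CCC1)C(C)(C)C=O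
F3 | step 8 | (2S,4aR,8aS)-1,1,4a-trimethyl-1,2,3,4,4a,5,6,8a-octahydronaphthalen-2-ol | O[C@H]1CC[C@]2(C)[C@H](C=CCC2)C1(C)C
F4 | step 10 | (2R,4aS,8aS)-1,1,4a-trimethyl-1,2,3,4,4a,5,6,8a-octahydronaphthalene-2,6-diol (C6 epimers) | O[C@@H]1CC[C@]2(C)[C@H](C=CC(O)C2)C1(C)C
F5 | step 12 | (4aS,6R,8aR)-6-hydroxy-1-[(Z)-hydroxymethylidene]-5,5,8a-trimethyl-4a,5,6,7,8,8a-hexahydronaphthalen-2(1H)-one | O[C@@H]1CC[C@]2(C)[C@H](C=CC(=O)/C2=C\O)C1(C)C
F6 | step 12 | (4aS,6R,8aR)-1-[(E)-{[tert-butyl(dimethyl)silyl]oxy}methylidene]-6-hydroxy-5,5,8a-trimethyl-4a,5,6,7,8,8a-hexahydronaphthalen-2(1H)-one | O[C@@H]1CC[C@]2(C)[C@H](C=CC(=O)/C2=C/O[Si](C)(C)C(C)(C)C)C1(C)C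
F7 | step 12 | (2R,4aS,6R,8aR)-1-[(E)-{[tert-butyl(dimethyl)silyl]oxy}methylidene]-2,5,5,8a-tetramethyl-1,2,4a,5,6,7,8,8a-octahydronaphthalene-2,6-diol | O[C@@H]1CC[C@]2(C)[C@H](C=C[C@@](C)(O)/C2=C/O[Si](C)(C)C(C)(C)C)C1(C)C
F8 | step 12 | (1S,2R,4aS,6R,8aR)-1-({[tert-butyl(dimethyl)silyl]oxy}methyl)-2,5,5,8a-tetramethyldecahydronaphthalene-2,6-diol | O[C@@H]1CC[C@]2(C)[C@H](CC[C@@](C)(O)[C@@H]2CO[Si](C)(C)C(C)(C)C)C1(C)C
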